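**Plan**

- Retrosynthetic cuts, in order: the O–Si bond at O7; the C2–C1' bond between ring C and ring B; the aryl C4'–O bond of the pyran ring fused to ring B (ring D); the C6–prenyl bond; ring C of a chromone back to an acetophenone.
- Forward: ring C is closed on a brominated acetophenone (chromone through an enaminone) and the prenyl group is put on C6 by Stille coupling. Separately, ring D is closed on a ring B aldehyde after Z-olefination and double methyl addition, and the bromide at C1' becomes a boronic acid. The halves are joined at C2–C1' and desilylation ends the route.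
- Feature that makes the key event possible: in ring D the oxygen is bound to the fully substituted C2'' (two methyl groups), so its alkoxide has no β-hydrogen to lose at palladium, and the cis C3''=C4'' bond holds it over C4'. C4' is para to C1', so an iodide at C4' and a bromide at C1' can be used one after the other.
- Stereochemistry: the only stereocenter, C2 (S), comes from catalyst control in the conjugate addition of the ring B boronic acid to the chromone. The cis geometry of ring D comes from the Still–Gennari olefination.

Key step: step 6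

Assumption: the (R)-pyridine-oxazoline ligand is taken to steer the aryl group to the Re face of C2 of the chromone, by analogy with its sense on β-substituted cyclic enones; should the sense be the opposite one, the (S)-ligand is used in step 8.

**Route**

Step 1
Reactants: 1 1-(5-bromo-2,4-dihydroxyphenyl)ethan-1-one; 2 chlorotri(propan-2-yl)silane
Product: 3 1-{5-bromo-2-hydroxy-4-[tri(propan-2-yl)silyloxy]phenyl}ethan-1-one
Conditions: 2 (1.1 equiv), imidazole (2.2 equiv), DMF, 0 °C to rt
Reagents that add atoms: 2 chlorotri(propan-2-yl)silane, CC(C)[Si](Cl)(C(C)C)C(C)C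
Why: The 2-OH is held in a hydrogen bond to the acetyl carbonyl and is less acidic, so O-silylation (silyl ether formation) should take place at the free 4-OH only.

Step 2
Reactants: 3 1-{5-bromo-2-hydroxy-4-[tri(propan-2-yl)silyloxy]phenyl}ethan-1-one; 4 1,1-dimethoxy-N,N-dimethylmethanamine (N,N-dimethylformamide dimethyl acetal)
Product: 6 6-bromo-7-[tri(propan-2-yl)silyloxy]-4H-chromen-4-one, via enaminone 5 (not isolated)
Conditions: 4 (2 equiv), toluene, 100 °C; concentrate; then TsOH·H2O (1.2 equiv), CH2Cl2, rt
Reagents that add atoms: 4 1,1-dimethoxy-N,N-dimethylmethanamine, COC(OC)N(C)C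
Why: Condensation of the methyl ketone with the amide acetal gives the enaminone, and acid-promoted addition of the 2-OH to its β-carbon with loss of dimethylamine (enaminone route to chromones) should close ring C without touching the aryl silyl ether or the bromide.

Step 3
Reactants: 6 6-bromo-7-[tri(propan-2-yl)silyloxy]-4H-chromen-4-one; 7 tributyl(3-methylbut-2-en-1-yl)stannane
Product: 8 6-(3-methylbut-2-en-1-yl)-7-[tri(propan-2-yl)silyloxy]-4H-chromen-4-one
Conditions: 7 (1.5 equiv), Pd(PPh3)4 (5 mol %), DMF, 95 °C
Reagents that add atoms: 7 tributyl(3-methylbut-2-en-1-yl)stannane, CCCC[Sn](CCCC)(CCCC)CC=C(C)C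
Why: Stille coupling (oxidative addition of zerovalent palladium to the C6–Br bond, transmetalation of the allylstannane, reductive elimination) should give the linear prenyl arene under neutral conditions that spare the silyl ether and the chromone.

Step 4
Reactants: 9 5-bromo-2-iodobenzaldehyde; 10 methyl 2-[bis(2,2,2-trifluoroethoxy)phosphoryl]acetate
Product: 11 methyl (Z)-3-(5-bromo-2-iodophenyl)prop-2-enoate
Conditions: 10 (1.1 equiv), KN(SiMe3)2 (1.1 equiv), 18-crown-6 (3 equiv), THF, −78 °C
Reagents that add atoms: 10 methyl 2-[bis(2,2,2-trifluoroethoxy)phosphoryl]acetate, COC(=O)CP(=O)(OCC(F)(F)F)OCC(F)(F)F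
Why: Still–Gennari olefination: the electron-poor phosphonate with a dissociated potassium counter-ion eliminates fast from the kinetically formed adduct, which should give the Z-enoate that later brings the oxygen within reach of the iodine-bearing carbon.

Step 5
Reactants: 11 methyl (Z)-3-(5-bromo-2-iodophenyl)prop-2-enoate; 12 methylmagnesium bromide
Product: 14 (Z)-4-(5-bromo-2-iodophenyl)-2-methylbut-3-en-2-ol, via methyl ketone 13 (not isolated)
Conditions: 12 (3.2 equiv), THF, −78 to 0 °C; then sat. aq. NH4Cl
Reagents that add atoms: 12 methylmagnesium bromide, C[Mg]Br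
Why: Double Grignard 1,2-addition to the ester through the methyl ketone should give the tertiary alcohol with the Z-alkene intact (the same change that opens coumarins to Z-configured carbinols), and MeMgBr does not exchange with aryl iodides or bromides at this temperature.

Step 6
Reactants: 14 (Z)-4-(5-bromo-2-iodophenyl)-2-methylbut-3-en-2-ol
Product: 15 6-bromo-2,2-dimethyl-2H-chromene
Conditions: Pd(OAc)2 (3 mol %), 2-(di-tert-butylphosphino)-1,1'-binaphthyl (4 mol %), Cs2CO3 (1.5 equiv), toluene, 65 °C
Reagents that add atoms: none
Why: Zerovalent palladium formed from Pd(OAc)2 and the bulky phosphine adds oxidatively to the carbon–iodine bond of 14 (the carbon that becomes C4' of ring B), carbonate-assisted exchange of iodide for the tertiary alkoxide gives a seven-membered aryl(alkoxo) complex of divalent palladium, and C–O reductive elimination releases 15 and the zerovalent catalyst. The closest known reaction type is the intramolecular Buchwald–Hartwig etherification of aryl halides with tertiary alcohols, which gives 2,2-dimethylchromans; here the saturated tether is replaced by a Z-alkene. The one ring closed is the six-membered pyran ring D, formed by reductive elimination from the seven-membered palladacycle (formally a 6-exo attack of oxygen on the aryl carbon). No stereocenter is created, and the Z-geometry set in step 4 is carried into the ring as the C3''=C4'' bond. The step needs chemoselectivity for carbon–iodine over carbon–bromine, which the weaker carbon–iodine bond should secure at 65 °C so that bromine stays for step 7, and it needs C–O reductive elimination to outrun β-hydride elimination, which is secured because the oxygen sits on the quaternary gem-dimethyl carbon (no β-hydrogen on the alkoxide) and the bulky ligand speeds reductive elimination.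

Step 7
Reactants: 15 6-bromo-2,2-dimethyl-2H-chromene; 16 tri(propan-2-yl) borate; 17 water
Product: 20 (2,2-dimethyl-2H-chromen-6-yl)boronic acid, via aryllithium 18 (not isolated), via lithium borate 19 (not isolated)
Conditions: n-BuLi (1.1 equiv), THF, −78 °C; 16 (1.5 equiv), −78 °C to rt; then aq. HCl (1 M), 0 °C
Reagents that add atoms: 16 tri(propan-2-yl) borate, CC(C)OB(OC(C)C)OC(C)C; 17 water, O
Why: Bromine–lithium exchange at −78 °C is faster than any attack on the chromene, the aryllithium is trapped by the borate ester as an ate complex, and brief hydrolysis with dilute acid should give the boronic acid.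

Step 8
Reactants: 8 6-(3-methylbut-2-en-1-yl)-7-[tri(propan-2-yl)silyloxy]-4H-chromen-4-one; 20 (2,2-dimethyl-2H-chromen-6-yl)boronic acid
Product: 21 (2S)-2-(2,2-dimethyl-2H-chromen-6-yl)-6-(3-methylbut-2-en-1-yl)-7-[tri(propan-2-yl)silyloxy]-2,3-dihydro-4H-chromen-4-one
Conditions: 20 (2 equiv), Pd(OCOCF3)2 (5 mol %), (R)-4-tert-butyl-2-(pyridin-2-yl)-4,5-dihydro-1,3-oxazole (6 mol %), NH4PF6 (30 mol %), H2O (5 equiv), ClCH2CH2Cl, 60 °C
Reagents that add atoms: none
Why: Palladium-catalysed asymmetric conjugate addition of an arylboronic acid to a chromone (Hayashi–Miyaura-type 1,4-addition with a cationic pyridine-oxazoline complex of divalent palladium) proceeds by transmetalation, insertion of C2=C3 into the aryl–palladium bond and protonolysis of the palladium enolate by water; the tert-butyl group of the (R)-ligand shields one face so that the aryl group should add to the Re face of C2 and set the (S) configuration, and the isolated prenyl and chromene alkenes are poorer acceptors than the enone.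

Step 9
Reactants: 21 (2S)-2-(2,2-dimethyl-2H-chromen-6-yl)-6-(3-methylbut-2-en-1-yl)-7-[tri(propan-2-yl)silyloxy]-2,3-dihydro-4H-chromen-4-one
Product: 22 Dinklagin A, (2S)-2-(2,2-dimethyl-2H-chromen-6-yl)-7-hydroxy-6-(3-methylbut-2-en-1-yl)-2,3-dihydro-4H-chromen-4-one
Conditions: Bu4NF (1.2 equiv), AcOH (1.3 equiv), THF, 0 °C
Reagents that add atoms: none
Why: Fluoride-mediated desilylation cleaves the aryl O–Si bond, and the acetic acid buffer should keep the base-labile C2 stereocenter (retro-oxa-Michael path) and the acid-labile prenyl and chromene units away from either extreme.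

**Compound list**

1 | 1-(5-bromo-2,4-dihydroxyphenyl)ethan-1-one | CC(=O)c1cc(Br)c(O)cc1O | starting material
2 | chlorotri(propan-2-yl)silane | CC(C)[Si](Cl)(C(C)C)C(C)C | starting material
3 | 1-{5-bromo-2-hydroxy-4-[tri(propan-2-yl)silyloxy]phenyl}ethan-1-one | CC(=O)c1cc(Br)c(O[Si](C(C)C)(C(C)C)C(C)C)cc1O | intermediate
4 | 1,1-dimethoxy-N,N-dimethylmethanamine | COC(OC)N(C)C | starting material
5 | (E)-1-{5-bromo-2-hydroxy-4-[tri(propan-2-yl)silyloxy]phenyl}-3-(dimethylamino)prop-2-en-1-one | CN(C)/C=C/C(=O)c1cc(Br)c(O[Si](C(C)C)(C(C)C)C(C)C)cc1O | intermediate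
6 | 6-bromo-7-[tri(propan-2-yl)silyloxy]-4H-chromen-4-one | O=C1C=COc2cc(O[Si](C(C)C)(C(C)C)C(C)C)c(Br)cc12 | intermediate
7 | tributyl(3-methylbut-2-en-1-yl)stannane | CCCC[Sn](CCCC)(CCCC)CC=C(C)C | starting material
8 | 6-(3-methylbut-2-en-1-yl)-7-[tri(propan-2-yl)silyloxy]-4H-chromen-4-one | CC(C)=CCc1cc2c(cc1O[Si](C(C)C)(C(C)C)C(C)C)OC=CC2=O | intermediate
9 | 5-bromo-2-iodobenzaldehyde | O=Cc1cc(Br)ccc1I | starting material
10 | methyl 2-[bis(2,2,2-trifluoroethoxy)phosphoryl]acetate | COC(=O)CP(=O)(OCC(F)(F)F)OCC(F)(F)F | starting material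
11 | methyl (Z)-3-(5-bromo-2-iodophenyl)prop-2-enoate | COC(=O)/C=C\c1cc(Br)ccc1I | intermediate
12 | methylmagnesium bromide | C[Mg]Br | starting material
13 | (Z)-4-(5-bromo-2-iodophenyl)but-3-en-2-one | CC(=O)/C=C\c1cc(Br)ccc1I | intermediate
14 | (Z)-4-(5-bromo-2-iodophenyl)-2-methylbut-3-en-2-ol | CC(C)(O)/C=C\c1cc(Br)ccc1I | intermediate
15 | 6-bromo-2,2-dimethyl-2H-chromene | CC1(C)C=Cc2cc(Br)ccc2O1 | intermediate
16 | tri(propan-2-yl) borate | CC(C)OB(OC(C)C)OC(C)C | starting material
17 | water | O | starting material
18 | (2,2-dimethyl-2H-chromen-6-yl)lithium | [Li]c1ccc2OC(C)(C)C=Cc2c1 | intermediate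
19 | lithium (2,2-dimethyl-2H-chromen-6-yl)tri(propan-2-yloxy)borate | [Li+].CC(C)O[B-](OC(C)C)(OC(C)C)c1ccc2OC(C)(C)C=Cc2c1 | intermediate
20 | (2,2-dimethyl-2H-chromen-6-yl)boronic acid | OB(O)c1ccc2OC(C)(C)C=Cc2c1 | intermediate
21 | (2S)-2-(2,2-dimethyl-2H-chromen-6-yl)-6-(3-methylbut-2-en-1-yl)-7-[tri(propan-2-yl)silyloxy]-2,3-dihydro-4H-chromen-4-one | CC(C)=CCc1cc2c(cc1O[Si](C(C)C)(C(C)C)C(C)C)O[C@H](c1ccc3c(c1)C=CC(C)(C)O3)CC2=O | intermediate
22 | Dinklagin A, (2S)-2-(2,2-dimethyl-2H-chromen-6-yl)-7-hydroxy-6-(3-methylbut-2-en-1-yl)-2,3-dihydro-4H-chromen-4-one | CC(C)=CCc1cc2c(cc1O)O[C@H](c1ccc3c(c1)C=CC(C)(C)O3)CC2=O | target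

**Count**

Total step count: 9. Longest linear sequence: 6 steps (steps 4 to 9).

**Steps most likely to fail**

Step 8. The insertion of C2=C3 may proceed with poor facial selectivity, because the chromone is made electron-rich by the 7-silyloxy group and may need forcing conditions under which the ligand-free background reaction gains ground. The fallback gives up catalyst control and sets out from 8 and 20. The addition is run with an achiral catalyst (Pd(OCOCF3)2 with 2,2'-bipyridine, aqueous ClCH2CH2Cl, 60 °C) to give the racemic silyl ether F1. A kinetic resolution by asymmetric transfer hydrogenation (RhCl(C5Me5)[(R,R)-TsDPEN] or its mirror image, whichever consumes the (2R)-ketone faster, HCO2H/Et3N, EtOAc, rt) should then reduce the unwanted enantiomer to the cis-flavan-4-ol F2. The untouched (2S)-ketone is 21, where the route is rejoined.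

Step 6. Carbon–oxygen reductive elimination from the seven-membered palladacycle may be slow, so that the arylpalladium intermediate is lost to hydrodehalogenation or begins to attack the carbon–bromine bond. The fallback closes the same bond without a metal and sets out from 10. Still–Gennari olefination of commercial 5-bromo-2-fluorobenzaldehyde with 10 should give methyl (Z)-3-(5-bromo-2-fluorophenyl)prop-2-enoate F3, and double addition of 12 gives (Z)-4-(5-bromo-2-fluorophenyl)-2-methylbut-3-en-2-ol F4. Its potassium alkoxide (KN(SiMe3)2, THF, then N-methylpyrrolidinone, 90 °C) should displace fluoride by intramolecular nucleophilic aromatic substitution, in which bromide cannot compete as leaving group. This gives 15, where the route is rejoined.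

Step 3. Allylic transposition during transmetalation and reductive elimination may deliver the branched 1,1-dimethylallyl isomer beside the prenyl compound. The fallback removes the ambiguity and sets out from 6. Stille coupling with allyltributylstannane (Pd(PPh3)4, DMF, 95 °C) gives 6-(prop-2-en-1-yl)-7-[tri(propan-2-yl)silyloxy]-4H-chromen-4-one F5. Cross-metathesis with 2-methylbut-2-ene (second-generation Grubbs catalyst, RuCl2(=CHPh)(H2IMes)(PCy3), CH2Cl2, 40 °C) should then turn the allyl group into the prenyl group while the electron-poor C2=C3 bond stays inert. This gives 8, where the route is rejoined.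

**Further compounds**

F1 | step 8 | racemic 2-(2,2-dimethyl-2H-chromen-6-yl)-6-(3-methylbut-2-en-1-yl)-7-[tri(propan-2-yl)silyloxy]-2,3-dihydro-4H-chromen-4-one | CC(C)=CCc1cc2c(cc1O[Si](C(C)C)(C(C)C)C(C)C)OC(c1ccc3c(c1)C=CC(C)(C)O3)CC2=O
F2 | step 8 | (2R,4R)-2-(2,2-dimethyl-2H-chromen-6-yl)-6-(3-methylbut-2-en-1-yl)-7-[tri(propan-2-yl)silyloxy]-3,4-dihydro-2H-chromen-4-ol | CC(C)=CCc1cc2c(cc1O[Si](C(C)C)(C(C)C)C(C)C)O[C@@H](c1ccc3c(c1)C=CC(C)(C)O3)C[C@H]2O
F3 | step 6 | methyl (Z)-3-(5-bromo-2-fluorophenyl)prop-2-enoate | COC(=O)/C=C\c1cc(Br)ccc1F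
F4 | step 6 | (Z)-4-(5-bromo-2-fluorophenyl)-2-methylbut-3-en-2-ol | CC(C)(O)/C=C\c1cc(Br)ccc1F
F5 | step 3 | 6-(prop-2-en-1-yl)-7-[tri(propan-2-yl)silyloxy]-4H-chromen-4-one | C=CCc1cc2c(cc1O[Si](C(C)C)(C(C)C)C(C)C)OC=CC2=O
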